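The numbers in the tables were computed on assumed constants, and the scatter is random.

If we balance the starting material, the limiting reagent with its charge 0.017 M smaller than the partner's 0.0204 M, each portion lost goes either to target or to self-condensation product, and these flasks turn on that split.

| flask | starting material | partner | remark | time |
|---|---|---|---|---|
| Saturday's | 0.017 M | 0.0204 M | run made earlier |  |
| Monday's | 0.024 M | 0.0204 M | run made earlier |  |
| Thursday's | 0.037 M | 0.0204 M | run made earlier |  |
| summer | 0.017 M | 0.0204 M (fed, over 3.0 h) | all else is in the flask from the start; the feed brings no volume worth counting | 4.0 h |
| dusk | 0.017 M (fed, over 3.0 h) | 0.0204 M | all else is in the flask from the start; the feed brings no volume worth counting | 4.0 h |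
| spring | 0.017 M | 0.0204 M | everything together at the start | 4.0 h |

- Saturday's (time / h: self-condensation product / %, target / %, starting material / %): 0.333: 52.1, 28.4, 19.9; 0.833: 58.4, 32.6, 10.5; 1.50: 62.4, 33.6, 6.8; 2.50: 62.9, 32.7, 2.5
- Monday's (time / h: self-condensation product / %, target / %, starting material / %): 0.417: 56.8, 29.1, 14.0; 1.00: 61.6, 32.1, 4.9; 2.00: 65.5, 32.4, 1.4; 3.00: 65.2, 29.9, 2.9
- Thursday's (time / h: self-condensation product / %, target / %, starting material / %): 0.417: 64.1, 27.9, 10.0; 1.00: 66.5, 28.6, 2.7; 2.00: 67.7, 27.0, 1.7; 3.00: 69.8, 30.2, 0.9

(scatter of a reading: 1 percentage point)

- the flask that comes out highest in amount of self-condensation product, in percent of the starting material charged; "all alike" if 1.5 percentage points covers them all (summer / dusk / spring / all alike)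
- amount of self-condensation product at the end, in percent of the starting material charged, summer
- amount of self-condensation product at the end, in percent of the starting material charged, dusk
- amount of self-condensation product at the end, in percent of the starting material charged, spring

- percentages count the starting material that a species holds: one self-condensation product counts as two

Target uses partner one for one, so we divide the starting material held in self-condensation product by ln(charged partner/partner left) and call the result Q. Thursday's last reading gives 0.0325 M. We read this as the switch concentration: the partner concentration B at which both routes use starting material equally, so that a share B/(B+Q) goes to target. Saturday's reading at 1.50 h gives 0.0323 M, although Thursday's charge is twice Saturday's. Saturday's first reading, 19.9% left after 0.333 h, read as second-order loss with the target share removed, gives a self-condensation half-life τ of 0.122 h at this charge.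

Now the settings. Charging everything together, as in spring, repeats Saturday's charges, so we expect about Saturday's last reading, 62.9% of product. Feeding the starting material, as in dusk, leaves the share at each partner level as it was, since B/(B+Q) holds no starting material, so we expect dusk near spring, somewhat lower for what remains unreacted. Feeding the partner, as in summer, changes the share: after one τ the summer flask has received 8.32 × 10⁻⁴ M of partner, far below Q. With tf the feed time and cB the partner charge, integrating the share over the second-order fall, we reckon summer's target at (τ·cB/(tf·Q))(ln(tf/τ)−1) = 5.62%, and, taking off as well the unreacted part τ/(t+τ) at the end time t, its product at 91.4%.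

The forecast says “the starting material burns off by self-condensation before the partner arrives” and names summer: 91% (84% to 95%) for summer, 62% (58% to 66%) for dusk, 64.5% (62% to 67%) for spring. Its spring figure stands 1.6 percentage points above the Saturday reading we took.

The flasks give 93.0% in summer, 61.9% in dusk and 64.4% in spring, so summer stands highest.

    starting material + partner → target, rate k1*[starting material]^2*[partner] (k = 240 L² mol⁻² min⁻¹)
    2 starting material → self-condensation product (k = 4.00 L mol⁻¹ min⁻¹)

In summer, self-condensation uses starting material 50 times as fast as the target step at 0.107 h and 1.7 times as fast at 4.00 h, where Q over summer's partner concentration stands at 1.66. For a neighbour of summer with 0.0051 M of partner, the reckoning with Q gives target 1.41%, and that flask holds 1.38%.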